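Ring B is disconnected across C9–C10 and C7–C8, so that quaternary C10, the atom tying ring A to C9, is created when a ring A 1-vinyl-2-methylcyclohexene (C10, C5, C6, C7) adds to a four-carbon ynoate supplying C8, C9, C17 and C11. One thermal Diels–Alder reaction closes ring B, makes two skeletal bonds and sets C10 under control of C4. The diene carries the C3 silyl ether and C4 as a tert-butyl ester, which shields the β face and stays distinct from the C11 methyl ester. The C5–C6 and C8–C9 alkenes left behind are used to set C5, grow the side chain and unveil the C8 methylene with C9.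

Key step: step 12

Remarks on the chemistry:
- Positions are given in labdane numbering (C1–C10 decalin, C11–C16 side chain, C17 on C8, C18 and C19 on C4, C20 on C10); α is the face opposite the C10 methyl. TBS = tert-butyldimethylsilyl, Tf = trifluoromethylsulfonyl.
- Assumption: the alkene geometry of 6 and the C6 configuration of 8 do not matter, because both elements are destroyed in steps 6 and 7.

Step 1
Reactants: 1 2-methylcyclohexane-1,3-dione; 2 allyl bromide
Product: 3 2-allyl-2-methylcyclohexane-1,3-dione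
Conditions: NaOH (1 M aq), H2O, rt
Reagents that add atoms: none
Why: SN2 C-alkylation of the stabilised dione enolate builds the quaternary carbon that becomes C4, and no stereocentre arises because the product keeps a mirror plane.

Step 2
Reactants: 3 2-allyl-2-methylcyclohexane-1,3-dione
Product: 4 (2S,3S)-2-allyl-3-hydroxy-2-methylcyclohexan-1-one
Conditions: baker's yeast, sucrose, H2O, 30 °C
Reagents that add atoms: none
Why: Enzymatic desymmetrising ketone reduction, an established reaction type for 2-alkyl-2-methylcyclohexane-1,3-diones, should reduce one enantiotopic carbonyl to give mainly the ketol with hydroxyl cis to allyl, fixing C3 (S) and quaternary C4 together; the minor diastereomer is removed by chromatography.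

Step 3
Reactants: 4 (2S,3S)-2-allyl-3-hydroxy-2-methylcyclohexan-1-one
Product: 5 (2S,3S)-2-allyl-3-(TBS-oxy)-2-methylcyclohexan-1-one
Conditions: TBSCl, imidazole, DMF, 40 °C
Reagents that add atoms: tert-butyldimethylsilyl chloride, CC(C)(C)[Si](C)(C)Cl
Why: Imidazole-promoted O-silylation protects the C3 alcohol against the enolate and hydride chemistry that follows, without touching either stereocentre.

Step 4
Reactants: 5 (2S,3S)-2-allyl-3-(TBS-oxy)-2-methylcyclohexan-1-one
Product: 6 (2S,3S)-3-(TBS-oxy)-2-methyl-2-[(E)-prop-1-en-1-yl]cyclohexan-1-one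
Conditions: RuHCl(CO)(PPh3)3 (5 mol %), toluene, 80 °C
Reagents that add atoms: none
Why: Ruthenium hydride-catalysed alkene isomerisation (hydrometalation then β-hydride elimination) moves the terminal alkene one position inward, where it stops because C4 is quaternary, so the later cleavage leaves exactly one carbon (C19) on C4.

Step 5
Reactants: 6 (2S,3S)-3-(TBS-oxy)-2-methyl-2-[(E)-prop-1-en-1-yl]cyclohexan-1-one
Product: 8 (2S,3S)-3-(TBS-oxy)-2,6-dimethyl-2-[(E)-prop-1-en-1-yl]cyclohexan-1-one (both C6 epimers), via lithium enolate 7 (not isolated)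
Conditions: LiN(i-Pr)2, THF, −78 °C; MeI, −78 to 0 °C
Reagents that add atoms: iodomethane, CI
Why: Enolate alkylation at the only enolisable α-carbon installs the future C20 methyl on C10; the new centre is formed as a mixture that converges in step 6.

Step 6
Reactants: 8 (2S,3S)-3-(TBS-oxy)-2,6-dimethyl-2-[(E)-prop-1-en-1-yl]cyclohexan-1-one
Product: 10 (5S,6S)-5-(TBS-oxy)-2,6-dimethyl-6-[(E)-prop-1-en-1-yl]cyclohex-1-en-1-yl trifluoromethanesulfonate, via potassium enolate 9 (not isolated)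
Conditions: KN(SiMe3)2, THF, −78 °C; PhNTf2, −78 °C to rt
Reagents that add atoms: N-phenylbis(trifluoromethanesulfonimide), O=S(=O)(N(c1ccccc1)S(=O)(=O)C(F)(F)F)C(F)(F)F
Why: O-sulfonylation of the only possible (tetrasubstituted) enolate gives the C5–C10 enol triflate, the reaction type used for 2,2,6-trisubstituted cyclohexanones, and removes the ketone before C19 is oxidised.

Step 7
Reactants: 10 (5S,6S)-5-(TBS-oxy)-2,6-dimethyl-6-[(E)-prop-1-en-1-yl]cyclohex-1-en-1-yl trifluoromethanesulfonate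
Product: 11 (1S,6S)-6-(TBS-oxy)-1,3-dimethyl-2-(trifluoromethylsulfonyloxy)cyclohex-2-ene-1-carbaldehyde
Conditions: OsO4 (2 mol %), NaIO4, 2,6-lutidine, dioxane/H2O, rt
Reagents that add atoms: sodium periodate, [Na+].[O-]I(=O)(=O)=O (oxygen relayed by OsO4, O=[Os](=O)(=O)=O)
Why: Lemieux–Johnson dihydroxylation and glycol cleavage should take the electron-richer disubstituted propenyl alkene and leave the hindered, electron-poor tetrasubstituted enol triflate, giving a non-enolisable aldehyde at C19.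

Step 8
Reactants: 11 (1S,6S)-6-(TBS-oxy)-1,3-dimethyl-2-(trifluoromethylsulfonyloxy)cyclohex-2-ene-1-carbaldehyde
Product: 12 (1S,6S)-6-(TBS-oxy)-1,3-dimethyl-2-(trifluoromethylsulfonyloxy)cyclohex-2-ene-1-carboxylic acid
Conditions: NaClO2, NaH2PO4, 2-methylbut-2-ene, t-BuOH/H2O, 0 °C to rt
Reagents that add atoms: sodium chlorite, [Na+].[O-]Cl=O
Why: Pinnick oxidation converts the hindered aldehyde to the acid under mildly acidic conditions that spare the silyl ether and triflate; with the ketone already masked as the enol triflate, the acid is not a β-keto acid and should not decarboxylate.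

Step 9
Reactants: 12 (1S,6S)-6-(TBS-oxy)-1,3-dimethyl-2-(trifluoromethylsulfonyloxy)cyclohex-2-ene-1-carboxylic acid
Product: 13 tert-butyl (1S,6S)-6-(TBS-oxy)-1,3-dimethyl-2-(trifluoromethylsulfonyloxy)cyclohex-2-ene-1-carboxylate
Conditions: Me2NCH(Ot-Bu)2, toluene, 80 °C
Reagents that add atoms: N,N-dimethylformamide di-tert-butyl acetal, CN(C)C(OC(C)(C)C)OC(C)(C)C
Why: Esterification by O-alkylation of the carboxylate with the tert-butyl cation released from the amide acetal does not require attack at the hindered carbonyl, so it suits the quaternary C4 acid.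

Step 10
Reactants: 13 tert-butyl (1S,6S)-6-(TBS-oxy)-1,3-dimethyl-2-(trifluoromethylsulfonyloxy)cyclohex-2-ene-1-carboxylate; 14 tributyl(vinyl)stannane
Product: 15 tert-butyl (1R,6S)-6-(TBS-oxy)-2-ethenyl-1,3-dimethylcyclohex-2-ene-1-carboxylate
Conditions: Pd(PPh3)4 (5 mol %), LiCl, THF, reflux
Reagents that add atoms: none
Why: Stille coupling (oxidative addition of zerovalent palladium into the enol triflate, chloride-assisted transmetalation from tin, reductive elimination) attaches C6–C7 and completes the diene; the stereocentres are not involved.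

Step 11
Reactants: 16 tert-butyldimethyl(prop-2-yn-1-yloxy)silane
Product: 18 methyl 4-(TBS-oxy)but-2-ynoate, via lithium acetylide 17 (not isolated)
Conditions: n-BuLi, THF, −78 °C; ClCO2Me, −78 to 0 °C
Reagents that add atoms: methyl chloroformate, COC(=O)Cl
Why: Deprotonation of the terminal alkyne and acylation of the acetylide with a chloroformate is the standard route to 4-oxygenated but-2-ynoates.

Step 12
Reactants: 15 tert-butyl (1R,6S)-6-(TBS-oxy)-2-ethenyl-1,3-dimethylcyclohex-2-ene-1-carboxylate; 18 methyl 4-(TBS-oxy)but-2-ynoate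
Product: 19 1-tert-butyl 5-methyl (1R,2S,4aS)-2-(TBS-oxy)-6-[(TBS-oxy)methyl]-1,4a-dimethyl-1,2,3,4,4a,7-hexahydronaphthalene-1,5-dicarboxylate
Conditions: 18 (3 equiv), BHT (cat.), neat, 120 °C, sealed tube
Reagents that add atoms: none
Why: A concerted, asynchronous thermal [4+2] cycloaddition, the Diels–Alder reaction of a 1-vinylcyclohexene with an acetylenic ester as used for drimane-type decalins, joins C7 to C8 and C10 to C9. Ring B closes as a six-membered ring in that single intermolecular cycloaddition and emerges as a 1,4-cyclohexadiene that cannot aromatise because C10 is quaternary. The orientation needed puts the ester-bearing alkyne carbon on C10: the largest HOMO coefficient of the diene lies on the unsubstituted terminus C7 and the largest LUMO coefficient of the ynoate on the carbon remote from the ester, so C7–C8 bonding leads. The only new stereocentre, C10, is controlled by C4: in the half-chair with the C3 silyl ether equatorial, the tert-butyl ester is pseudoaxial on the β face, so the ynoate should add to the α face and leave the C10 methyl β, cis to the ester. An alkyne dienophile poses no endo/exo question, and the excess of ynoate at moderate temperature is meant to outrun the 1,5-hydrogen shift open to the diene.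

Step 13
Reactants: 19 1-tert-butyl 5-methyl (1R,2S,4aS)-2-(TBS-oxy)-6-[(TBS-oxy)methyl]-1,4a-dimethyl-1,2,3,4,4a,7-hexahydronaphthalene-1,5-dicarboxylate
Product: 20 tert-butyl (1R,2S,4aS)-2-(TBS-oxy)-6-[(TBS-oxy)methyl]-5-(hydroxymethyl)-1,4a-dimethyl-1,2,3,4,4a,7-hexahydronaphthalene-1-carboxylate
Conditions: i-Bu2AlH, CH2Cl2, −78 °C
Reagents that add atoms: none
Why: Hydride reduction of the conjugated methyl ester gives the C11 allylic alcohol, while the tert-butyl ester on quaternary C4 is too hindered to react at this temperature; this also removes the conjugated acceptor before the radical hydrogenation.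

Step 14
Reactants: 20 tert-butyl (1R,2S,4aS)-2-(TBS-oxy)-6-[(TBS-oxy)methyl]-5-(hydroxymethyl)-1,4a-dimethyl-1,2,3,4,4a,7-hexahydronaphthalene-1-carboxylate
Product: 21 tert-butyl (1R,2S,4aS,8aR)-2-(TBS-oxy)-6-[(TBS-oxy)methyl]-5-(hydroxymethyl)-1,4a-dimethyl-1,2,3,4,4a,7,8,8a-octahydronaphthalene-1-carboxylate
Conditions: Mn(dpm)3 (10 mol %), PhSiH3, t-BuOOH, i-PrOH, rt, argon
Reagents that add atoms: none
Why: Metal-hydride hydrogen-atom-transfer hydrogenation puts H on C6 to give the tertiary C5 radical, which is quenched on the α face opposite the axial C10 methyl and C4 ester to set C5 as the trans ring fusion; the unactivated tetrasubstituted C8–C9 alkene is a poor acceptor for this transfer.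

Step 15
Reactants: 21 tert-butyl (1R,2S,4aS,8aR)-2-(TBS-oxy)-6-[(TBS-oxy)methyl]-5-(hydroxymethyl)-1,4a-dimethyl-1,2,3,4,4a,7,8,8a-octahydronaphthalene-1-carboxylate
Product: 22 tert-butyl (1R,2S,4aS,8aR)-2-(TBS-oxy)-6-[(TBS-oxy)methyl]-5-formyl-1,4a-dimethyl-1,2,3,4,4a,7,8,8a-octahydronaphthalene-1-carboxylate
Conditions: Dess–Martin periodinane, NaHCO3, CH2Cl2, rt
Reagents that add atoms: none
Why: Dess–Martin oxidation of the primary allylic alcohol gives an enal with no α-hydrogen to epimerise, and the buffer protects the silyl ethers.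

Step 16
Reactants: 22 tert-butyl (1R,2S,4aS,8aR)-2-(TBS-oxy)-6-[(TBS-oxy)methyl]-5-formyl-1,4a-dimethyl-1,2,3,4,4a,7,8,8a-octahydronaphthalene-1-carboxylate
Product: 23 tert-butyl (1R,2S,4aS,8aR)-2-(TBS-oxy)-6-[(TBS-oxy)methyl]-5-ethenyl-1,4a-dimethyl-1,2,3,4,4a,7,8,8a-octahydronaphthalene-1-carboxylate
Conditions: Ph3PCH3Br, KOt-Bu, THF, 0 °C to rt
Reagents that add atoms: methyltriphenylphosphonium bromide, C[P+](c1ccccc1)(c1ccccc1)c1ccccc1.[Br-]
Why: Wittig methylenation of the aldehyde adds C12 as a terminal vinyl group on C11, the handle for the sp3–sp2 coupling.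

Step 17
Reactants: 24 tert-butyl 3-oxobutanoate
Product: 25 tert-butyl (2E)-3-(trifluoromethylsulfonyloxy)but-2-enoate
Conditions: Tf2O, Me4NOH (aq), hexane, 5 °C
Reagents that add atoms: trifluoromethanesulfonic anhydride, O=S(=O)(OS(=O)(=O)C(F)(F)F)C(F)(F)F
Why: O-triflation of the non-chelated tetramethylammonium enolate of a β-keto ester is an established way to obtain the (E)-enol triflate, with the triflate trans to the ester.

Step 18
Reactants: 23 tert-butyl (1R,2S,4aS,8aR)-2-(TBS-oxy)-6-[(TBS-oxy)methyl]-5-ethenyl-1,4a-dimethyl-1,2,3,4,4a,7,8,8a-octahydronaphthalene-1-carboxylate; 25 tert-butyl (2E)-3-(trifluoromethylsulfonyloxy)but-2-enoate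
Product: 27 tert-butyl (1R,2S,4aS,8aR)-5-[(3E)-5-tert-butoxy-3-methyl-5-oxopent-3-en-1-yl]-2-(TBS-oxy)-6-[(TBS-oxy)methyl]-1,4a-dimethyl-1,2,3,4,4a,7,8,8a-octahydronaphthalene-1-carboxylate, via alkylborane 26 (not isolated)
Conditions: 9-BBN, THF, 0 °C to rt; then 25, Pd(dppf)Cl2 (5 mol %), K3PO4 (aq), DMF, rt to 50 °C
Reagents that add atoms: none
Why: Anti-Markovnikov hydroboration of the terminal vinyl group followed by B-alkyl Suzuki–Miyaura coupling, which retains the triflate geometry, forms C12–C13 and fixes the 13E enoate in one operation; the tetrasubstituted ring alkene does not hydroborate.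

Step 19
Reactants: 27 tert-butyl (1R,2S,4aS,8aR)-5-[(3E)-5-tert-butoxy-3-methyl-5-oxopent-3-en-1-yl]-2-(TBS-oxy)-6-[(TBS-oxy)methyl]-1,4a-dimethyl-1,2,3,4,4a,7,8,8a-octahydronaphthalene-1-carboxylate
Product: 28 tert-butyl (1R,2S,4aS,8aR)-5-[(3E)-5-tert-butoxy-3-methyl-5-oxopent-3-en-1-yl]-2-hydroxy-6-(hydroxymethyl)-1,4a-dimethyl-1,2,3,4,4a,7,8,8a-octahydronaphthalene-1-carboxylate
Conditions: HF·pyridine, pyridine, THF, 0 °C to rt
Reagents that add atoms: none
Why: Buffered fluoride desilylation frees the C3 and C17 hydroxyls and is mild enough for both tert-butyl esters and the enoate.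

Step 20
Reactants: 28 tert-butyl (1R,2S,4aS,8aR)-5-[(3E)-5-tert-butoxy-3-methyl-5-oxopent-3-en-1-yl]-2-hydroxy-6-(hydroxymethyl)-1,4a-dimethyl-1,2,3,4,4a,7,8,8a-octahydronaphthalene-1-carboxylate
Product: 29 tert-butyl (1R,2S,4aS,8aR)-2-acetoxy-6-(acetoxymethyl)-5-[(3E)-5-tert-butoxy-3-methyl-5-oxopent-3-en-1-yl]-1,4a-dimethyl-1,2,3,4,4a,7,8,8a-octahydronaphthalene-1-carboxylate
Conditions: Ac2O, pyridine, DMAP (cat.), CH2Cl2, rt
Reagents that add atoms: acetic anhydride, CC(=O)OC(C)=O
Why: DMAP-catalysed acylation installs the C3 acetate of the target and, in the same step, turns the C17 alcohol into the allylic leaving group for step 21.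

Step 21
Reactants: 29 tert-butyl (1R,2S,4aS,8aR)-2-acetoxy-6-(acetoxymethyl)-5-[(3E)-5-tert-butoxy-3-methyl-5-oxopent-3-en-1-yl]-1,4a-dimethyl-1,2,3,4,4a,7,8,8a-octahydronaphthalene-1-carboxylate
Product: 30 tert-butyl (1R,2S,4aR,5S,8aR)-2-acetoxy-5-[(3E)-5-tert-butoxy-3-methyl-5-oxopent-3-en-1-yl]-1,4a-dimethyl-6-methylidenedecahydronaphthalene-1-carboxylate
Conditions: Pd(OAc)2 (5 mol %), n-Bu3P (5 mol %), HCO2NH4, 1,4-dioxane, 80 °C
Reagents that add atoms: none
Why: Palladium-catalysed formate hydrogenolysis of an allylic acetate should ionise only the C17 acetate to a π-allyl palladium formate on the α face of ring B (the β face is blocked by the axial C10 methyl), and loss of CO2 with hydride transfer from palladium to the more substituted terminus C9 gives the exocyclic C8–C17 alkene with H-9 α and the side chain β.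

Step 22
Reactants: 30 tert-butyl (1R,2S,4aR,5S,8aR)-2-acetoxy-5-[(3E)-5-tert-butoxy-3-methyl-5-oxopent-3-en-1-yl]-1,4a-dimethyl-6-methylidenedecahydronaphthalene-1-carboxylate
Product: 32 3β-acetoxy-agathic acid, via bis(trimethylsilyl) ester 31 (not isolated)
Conditions: TMSOTf, 2,6-lutidine, CH2Cl2, 0 °C; then H2O
Reagents that add atoms: none
Why: Silyl triflate-mediated tert-butyl ester cleavage (carbonyl O-silylation, loss of the tert-butyl group as isobutene, hydrolysis of the silyl esters on work-up) needs no attack at the hindered C19 carbonyl and, buffered by lutidine, should spare the acid-sensitive exocyclic alkene and the C3 acetate.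

Compound list
1 | 2-methylcyclohexane-1,3-dione | CC1C(=O)CCCC1=O | starting material
2 | allyl bromide | C=CCBr | starting material
3 | 2-allyl-2-methylcyclohexane-1,3-dione | C=CCC1(C)C(=O)CCCC1=O | intermediate
4 | (2S,3S)-2-allyl-3-hydroxy-2-methylcyclohexan-1-one | O=C1CCC[C@H](O)[C@]1(C)CC=C | intermediate
5 | (2S,3S)-2-allyl-3-(tert-butyldimethylsilyloxy)-2-methylcyclohexan-1-one | O=C1CCC[C@H](O[Si](C)(C)C(C)(C)C)[C@]1(C)CC=C | intermediate
6 | (2S,3S)-3-(tert-butyldimethylsilyloxy)-2-methyl-2-[(E)-prop-1-en-1-yl]cyclohexan-1-one | O=C1CCC[C@H](O[Si](C)(C)C(C)(C)C)[C@]1(C)/C=C/C | intermediate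
7 | lithium enolate of 6 (C1–C6 enolate) | [Li]OC1=CCC[C@H](O[Si](C)(C)C(C)(C)C)[C@]1(C)/C=C/C | intermediate
8 | (2S,3S)-3-(tert-butyldimethylsilyloxy)-2,6-dimethyl-2-[(E)-prop-1-en-1-yl]cyclohexan-1-one, C6 epimer mixture | O=C1C(C)CC[C@H](O[Si](C)(C)C(C)(C)C)[C@]1(C)/C=C/C | intermediate
9 | potassium enolate of 8 (tetrasubstituted) | [K]OC1=C(C)CC[C@H](O[Si](C)(C)C(C)(C)C)[C@]1(C)/C=C/C | intermediate
10 | (5S,6S)-5-(tert-butyldimethylsilyloxy)-2,6-dimethyl-6-[(E)-prop-1-en-1-yl]cyclohex-1-en-1-yl trifluoromethanesulfonate | O=S(=O)(OC1=C(C)CC[C@H](O[Si](C)(C)C(C)(C)C)[C@]1(C)/C=C/C)C(F)(F)F | intermediate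
11 | (1S,6S)-6-(tert-butyldimethylsilyloxy)-1,3-dimethyl-2-(trifluoromethylsulfonyloxy)cyclohex-2-ene-1-carbaldehyde | O=S(=O)(OC1=C(C)CC[C@H](O[Si](C)(C)C(C)(C)C)[C@]1(C)C=O)C(F)(F)F | intermediate
12 | (1S,6S)-6-(tert-butyldimethylsilyloxy)-1,3-dimethyl-2-(trifluoromethylsulfonyloxy)cyclohex-2-ene-1-carboxylic acid | O=S(=O)(OC1=C(C)CC[C@H](O[Si](C)(C)C(C)(C)C)[C@]1(C)C(=O)O)C(F)(F)F | intermediate
13 | tert-butyl (1S,6S)-6-(tert-butyldimethylsilyloxy)-1,3-dimethyl-2-(trifluoromethylsulfonyloxy)cyclohex-2-ene-1-carboxylate | O=S(=O)(OC1=C(C)CC[C@H](O[Si](C)(C)C(C)(C)C)[C@]1(C)C(=O)OC(C)(C)C)C(F)(F)F | intermediate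
14 | tributyl(vinyl)stannane | C=C[Sn](CCCC)(CCCC)CCCC | starting material
15 | tert-butyl (1R,6S)-6-(tert-butyldimethylsilyloxy)-2-ethenyl-1,3-dimethylcyclohex-2-ene-1-carboxylate (ring A diene) | C=CC1=C(C)CC[C@H](O[Si](C)(C)C(C)(C)C)[C@]1(C)C(=O)OC(C)(C)C | intermediate
16 | tert-butyldimethyl(prop-2-yn-1-yloxy)silane | C#CCO[Si](C)(C)C(C)(C)C | starting material
17 | lithium acetylide of 16 | [Li]C#CCO[Si](C)(C)C(C)(C)C | intermediate
18 | methyl 4-(tert-butyldimethylsilyloxy)but-2-ynoate | COC(=O)C#CCO[Si](C)(C)C(C)(C)C | intermediate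
19 | 1-tert-butyl 5-methyl (1R,2S,4aS)-2-(tert-butyldimethylsilyloxy)-6-[(tert-butyldimethylsilyloxy)methyl]-1,4a-dimethyl-1,2,3,4,4a,7-hexahydronaphthalene-1,5-dicarboxylate (5,8-diene cycloadduct) | COC(=O)C1=C(CO[Si](C)(C)C(C)(C)C)CC=C2[C@]1(C)CC[C@H](O[Si](C)(C)C(C)(C)C)[C@]2(C)C(=O)OC(C)(C)C | intermediate
20 | tert-butyl (1R,2S,4aS)-2-(tert-butyldimethylsilyloxy)-6-[(tert-butyldimethylsilyloxy)methyl]-5-(hydroxymethyl)-1,4a-dimethyl-1,2,3,4,4a,7-hexahydronaphthalene-1-carboxylate | OCC1=C(CO[Si](C)(C)C(C)(C)C)CC=C2[C@]1(C)CC[C@H](O[Si](C)(C)C(C)(C)C)[C@]2(C)C(=O)OC(C)(C)C | intermediate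
21 | tert-butyl (1R,2S,4aS,8aR)-2-(tert-butyldimethylsilyloxy)-6-[(tert-butyldimethylsilyloxy)methyl]-5-(hydroxymethyl)-1,4a-dimethyl-1,2,3,4,4a,7,8,8a-octahydronaphthalene-1-carboxylate | OCC1=C(CO[Si](C)(C)C(C)(C)C)CC[C@@H]2[C@]1(C)CC[C@H](O[Si](C)(C)C(C)(C)C)[C@]2(C)C(=O)OC(C)(C)C | intermediate
22 | tert-butyl (1R,2S,4aS,8aR)-2-(tert-butyldimethylsilyloxy)-6-[(tert-butyldimethylsilyloxy)methyl]-5-formyl-1,4a-dimethyl-1,2,3,4,4a,7,8,8a-octahydronaphthalene-1-carboxylate | O=CC1=C(CO[Si](C)(C)C(C)(C)C)CC[C@@H]2[C@]1(C)CC[C@H](O[Si](C)(C)C(C)(C)C)[C@]2(C)C(=O)OC(C)(C)C | intermediate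
23 | tert-butyl (1R,2S,4aS,8aR)-2-(tert-butyldimethylsilyloxy)-6-[(tert-butyldimethylsilyloxy)methyl]-5-ethenyl-1,4a-dimethyl-1,2,3,4,4a,7,8,8a-octahydronaphthalene-1-carboxylate | C=CC1=C(CO[Si](C)(C)C(C)(C)C)CC[C@@H]2[C@]1(C)CC[C@H](O[Si](C)(C)C(C)(C)C)[C@]2(C)C(=O)OC(C)(C)C | intermediate
24 | tert-butyl 3-oxobutanoate | CC(=O)CC(=O)OC(C)(C)C | starting material
25 | tert-butyl (2E)-3-(trifluoromethylsulfonyloxy)but-2-enoate | CC(C)(C)OC(=O)/C=C(\C)OS(=O)(=O)C(F)(F)F | intermediate
26 | B-alkyl-9-borabicyclo[3.3.1]nonane from 23 (boron on C12) | C(CC1=C(CO[Si](C)(C)C(C)(C)C)CC[C@@H]2[C@]1(C)CC[C@H](O[Si](C)(C)C(C)(C)C)[C@]2(C)C(=O)OC(C)(C)C)B1C2CCCC1CCC2 | intermediate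
27 | tert-butyl (1R,2S,4aS,8aR)-5-[(3E)-5-tert-butoxy-3-methyl-5-oxopent-3-en-1-yl]-2-(tert-butyldimethylsilyloxy)-6-[(tert-butyldimethylsilyloxy)methyl]-1,4a-dimethyl-1,2,3,4,4a,7,8,8a-octahydronaphthalene-1-carboxylate | CC(C)(C)OC(=O)/C=C(\C)CCC1=C(CO[Si](C)(C)C(C)(C)C)CC[C@@H]2[C@]1(C)CC[C@H](O[Si](C)(C)C(C)(C)C)[C@]2(C)C(=O)OC(C)(C)C | intermediate
28 | tert-butyl (1R,2S,4aS,8aR)-5-[(3E)-5-tert-butoxy-3-methyl-5-oxopent-3-en-1-yl]-2-hydroxy-6-(hydroxymethyl)-1,4a-dimethyl-1,2,3,4,4a,7,8,8a-octahydronaphthalene-1-carboxylate | CC(C)(C)OC(=O)/C=C(\C)CCC1=C(CO)CC[C@@H]2[C@]1(C)CC[C@H](O)[C@]2(C)C(=O)OC(C)(C)C | intermediate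
29 | tert-butyl (1R,2S,4aS,8aR)-2-acetoxy-6-(acetoxymethyl)-5-[(3E)-5-tert-butoxy-3-methyl-5-oxopent-3-en-1-yl]-1,4a-dimethyl-1,2,3,4,4a,7,8,8a-octahydronaphthalene-1-carboxylate | CC(C)(C)OC(=O)/C=C(\C)CCC1=C(COC(C)=O)CC[C@@H]2[C@]1(C)CC[C@H](OC(C)=O)[C@]2(C)C(=O)OC(C)(C)C | intermediate
30 | tert-butyl (1R,2S,4aR,5S,8aR)-2-acetoxy-5-[(3E)-5-tert-butoxy-3-methyl-5-oxopent-3-en-1-yl]-1,4a-dimethyl-6-methylidenedecahydronaphthalene-1-carboxylate | C=C1CC[C@@H]2[C@](C)(CC[C@H](OC(C)=O)[C@]2(C)C(=O)OC(C)(C)C)[C@H]1CC/C(C)=C/C(=O)OC(C)(C)C | intermediate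
31 | bis(trimethylsilyl) ester of the target diacid | C=C1CC[C@@H]2[C@](C)(CC[C@H](OC(C)=O)[C@]2(C)C(=O)O[Si](C)(C)C)[C@H]1CC/C(C)=C/C(=O)O[Si](C)(C)C | intermediate
32 | 3β-acetoxy-agathic acid, (1R,2S,4aR,5S,8aR)-2-acetoxy-5-[(3E)-4-carboxy-3-methylbut-3-en-1-yl]-1,4a-dimethyl-6-methylidenedecahydronaphthalene-1-carboxylic acid | C=C1CC[C@@H]2[C@](C)(CC[C@H](OC(C)=O)[C@]2(C)C(=O)O)[C@H]1CC/C(C)=C/C(=O)O | target

Total step count: 22 steps.
Longest linear sequence: 20 steps (steps 1–10, 12–16 and 18–22; steps 11 and 17 are side branches).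

Steps most likely to fail

1. Step 12 (key cycloaddition). The ynoate may add too slowly at the fully substituted diene terminus C10, letting the diene drift by 1,5-hydrogen shift, or it may bond in the reverse orientation. The fallback sets out from 15 and swaps the dienophile for symmetrical, much more reactive dimethyl but-2-ynedioate (neat, 110 °C), which has no orientation question and should give the triester cycloadduct F1. Reduction of both methyl esters with i-Bu2AlH (CH2Cl2, −78 °C) should give the C11,C17-diol F2. Selective silylation of the less hindered C17 hydroxyl (TBSCl, imidazole, CH2Cl2, −20 °C; the C11 hydroxyl sits next to quaternary C10) rejoins the route at 20. This fallback does not address poor facial selectivity at C10.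

2. Step 14 (radical hydrogenation). Hydrogen-atom transfer may also reach the C8–C9 alkene, the C5 radical may rearrange by 1,2-vinyl shift through a cyclopropylcarbinyl radical, or the hindered alkene may react incompletely. The fallback sets out from 19 and replaces the radical process by heterogeneous hydrogenation (H2, PtO2, EtOAc/AcOH, elevated pressure). Syn addition from the α face, away from the C10 methyl and the C4 ester, should give the trans-fused enoate F3, while the tetrasubstituted conjugated alkene is too hindered to adsorb. Reduction of the C11 methyl ester with i-Bu2AlH then returns to the route at 21.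

3. Step 21 (allylic hydrogenolysis). Hydride may be delivered to C17 instead of C9, re-forming a tetrasubstituted ring alkene; ionisation of the hindered acetate may be slow; or hydride may arrive from the β face. The fallback sets out from 27 and uses a metal-free reductive 1,3-transposition instead. Selective methanolysis of the primary allylic silyl ether (pyridinium p-toluenesulfonate, MeOH, 0 °C) should give the C17 alcohol F4. Mitsunobu displacement with 2-nitrobenzenesulfonylhydrazide (PPh3, diethyl azodicarboxylate, THF, −30 °C to rt) and loss of the sulfinic acid give an allylic diazene. Its retro-ene loss of N2 places H on C9 from the open α face and should give the 8(17)-ene silyl ether F5. HF·pyridine then frees the C3 alcohol F6, and acetylation (Ac2O, pyridine, DMAP) rejoins the route at 30.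

Further compounds
F1 | step 12 | 1-tert-butyl 5,6-dimethyl (1R,2S,4aS)-2-(tert-butyldimethylsilyloxy)-1,4a-dimethyl-1,2,3,4,4a,7-hexahydronaphthalene-1,5,6-tricarboxylate | COC(=O)C1=C(C(=O)OC)CC=C2[C@]1(C)CC[C@H](O[Si](C)(C)C(C)(C)C)[C@]2(C)C(=O)OC(C)(C)C
F2 | step 12 | tert-butyl (1R,2S,4aS)-2-(tert-butyldimethylsilyloxy)-5,6-bis(hydroxymethyl)-1,4a-dimethyl-1,2,3,4,4a,7-hexahydronaphthalene-1-carboxylate | OCC1=C(CO)CC=C2[C@]1(C)CC[C@H](O[Si](C)(C)C(C)(C)C)[C@]2(C)C(=O)OC(C)(C)C
F3 | step 14 | 1-tert-butyl 5-methyl (1R,2S,4aS,8aR)-2-(tert-butyldimethylsilyloxy)-6-[(tert-butyldimethylsilyloxy)methyl]-1,4a-dimethyl-1,2,3,4,4a,7,8,8a-octahydronaphthalene-1,5-dicarboxylate | COC(=O)C1=C(CO[Si](C)(C)C(C)(C)C)CC[C@@H]2[C@]1(C)CC[C@H](O[Si](C)(C)C(C)(C)C)[C@]2(C)C(=O)OC(C)(C)C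
F4 | step 21 | tert-butyl (1R,2S,4aS,8aR)-5-[(3E)-5-tert-butoxy-3-methyl-5-oxopent-3-en-1-yl]-2-(tert-butyldimethylsilyloxy)-6-(hydroxymethyl)-1,4a-dimethyl-1,2,3,4,4a,7,8,8a-octahydronaphthalene-1-carboxylate | CC(C)(C)OC(=O)/C=C(\C)CCC1=C(CO)CC[C@@H]2[C@]1(C)CC[C@H](O[Si](C)(C)C(C)(C)C)[C@]2(C)C(=O)OC(C)(C)C
F5 | step 21 | tert-butyl (1R,2S,4aR,5S,8aR)-5-[(3E)-5-tert-butoxy-3-methyl-5-oxopent-3-en-1-yl]-2-(tert-butyldimethylsilyloxy)-1,4a-dimethyl-6-methylidenedecahydronaphthalene-1-carboxylate | C=C1CC[C@@H]2[C@](C)(CC[C@H](O[Si](C)(C)C(C)(C)C)[C@]2(C)C(=O)OC(C)(C)C)[C@H]1CC/C(C)=C/C(=O)OC(C)(C)C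
F6 | step 21 | tert-butyl (1R,2S,4aR,5S,8aR)-5-[(3E)-5-tert-butoxy-3-methyl-5-oxopent-3-en-1-yl]-2-hydroxy-1,4a-dimethyl-6-methylidenedecahydronaphthalene-1-carboxylate | C=C1CC[C@@H]2[C@](C)(CC[C@H](O)[C@]2(C)C(=O)OC(C)(C)C)[C@H]1CC/C(C)=C/C(=O)OC(C)(C)C
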